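The furofuran core (lignan numbering: C-7/C-8/C-9 on the side of the syringyl ring with the two-unit chain, primed atoms on the other side) is disconnected at the benzylic C-7′–O-9 ether bond and at C-8–C-8′, back to an acyclic epoxy cinnamyl ether. One titanocene-mediated radical–polar cascade closes both tetrahydrofuran rings: the epoxide-derived C-8 radical cyclises onto the styrene, and C-7′, oxidised with iodine, is captured by O-9. The step exploits the cis-fused 3,7-dioxabicyclo[3.3.0]octane with both aryl rings on its convex face and the cation-stabilising trialkoxyphenyl ring on C-7′: stereocentre C-7 alone dictates C-8, C-8′ and C-7′, whatever the epoxide configuration. Three Evans glycolate aldols, two followed by Mitsunobu inversion, build the arylglycerol units.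

Key step: step 11

Remark on names: S1 is the syringyl ring on C-7, S2 the syringyl ring on C-7′; G3 is the guaiacylglycerol unit on S2 (erythro, αS,βR), G2 the inner unit on S1 (threo, αR,βR), G1 the terminal unit on G2 (erythro, αR,βS); α is the benzylic carbon and β the aryloxy-bearing carbon of each unit; ring A is the tetrahydrofuran holding C-7, ring B the one holding C-7′.
Assumption: canolol (6) and both enantiomers of 4-benzyl-3-(chloroacetyl)oxazolidin-2-one (7, 22) are taken as catalogue compounds.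

Step 1
Reactants: 1 syringaldehyde
Product: 2 3,5-dimethoxy-4-(triisopropylsilyloxy)benzaldehyde
Conditions: TIPSCl, imidazole, DMF, rt
Reagents that add atoms: triisopropylsilyl chloride, CC(C)[Si](Cl)(C(C)C)C(C)C
Why: Imidazole-promoted O-silylation of the hindered phenol gives a silyl ether that should survive the Grignard, alkoxide and radical steps and is later cleaved by fluoride faster than alkyl silyl ethers; no stereocentre is formed.

Step 2
Reactants: 2 3,5-dimethoxy-4-(triisopropylsilyloxy)benzaldehyde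
Product: 3 racemic 1-[3,5-dimethoxy-4-(triisopropylsilyloxy)phenyl]prop-2-en-1-ol
Conditions: CH2=CHMgBr, THF, −78 °C to 0 °C; aq. NH4Cl
Reagents that add atoms: vinylmagnesium bromide, C=C[Mg]Br
Why: Grignard 1,2-addition of the vinyl nucleophile to the aldehyde gives the aryl vinyl carbinol as a racemate, its carbinol carbon being the future C-7.

Step 3
Reactants: 3 racemic aryl vinyl carbinol (only its (R)-enantiomer is consumed)
Product: 4 (S)-[3,5-dimethoxy-4-(triisopropylsilyloxy)phenyl][(2R)-oxiran-2-yl]methanol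
Conditions: Ti(OiPr)4 (10 mol%), L-(+)-DIPT (12 mol%), t-BuOOH (0.55 equiv), 4 Å molecular sieves, CH2Cl2, −20 °C
Reagents that add atoms: tert-butyl hydroperoxide, CC(C)(C)OO
Why: Sharpless kinetic resolution (titanium tartrate-catalysed epoxidation of a secondary allylic alcohol): with L-(+)-DIPT the (R)-enantiomer of 3 is epoxidised much faster than the (S)-enantiomer and oxygen is delivered anti to the aryl group, so that at about half conversion the erythro epoxy alcohol with the C-7 configuration of the target should be isolated and unreacted (S)-3 separated (the carbinol descriptor changes to S only because oxiranyl outranks aryl).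

Step 4
Reactants: 4 erythro epoxy alcohol
Product: 5 (2R)-2-[(S)-(allyloxy)[3,5-dimethoxy-4-(triisopropylsilyloxy)phenyl]methyl]oxirane
Conditions: NaH, allyl bromide, Bu4NI (cat.), THF, 0 °C
Reagents that add atoms: allyl bromide, C=CCBr
Why: Williamson ether synthesis on the sodium alkoxide with the reactive allyl bromide at 0 °C, where O-alkylation should outrun Payne rearrangement of the epoxy alkoxide; both stereocentres are untouched.

Step 5
Reactants: 6 canolol (2,6-dimethoxy-4-vinylphenol); 7 (S)-4-benzyl-3-(chloroacetyl)oxazolidin-2-one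
Product: 8 (S)-4-benzyl-3-[(2,6-dimethoxy-4-vinylphenoxy)acetyl]oxazolidin-2-one
Conditions: K2CO3, DMF, rt
Reagents that add atoms: none
Why: Williamson-type SN2 O-alkylation of the phenoxide by the activated α-chloro imide attaches the glycolyl unit already bound to the Evans auxiliary; no new stereocentre.

Step 6
Reactants: 8 aryloxyacetyl imide; 9 4-(benzyloxy)-3-methoxybenzaldehyde
Product: 11 (2S,3R) syn-aldol imide of the S2–G3 unit, via dibutylboron enolate 10 (not isolated)
Conditions: Bu2BOTf, i-Pr2NEt, CH2Cl2, −78 °C to 0 °C; then 9, −78 °C to 0 °C; pH 7 buffer, MeOH, H2O2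
Reagents that add atoms: none
Why: Evans syn-aldol reaction: the (Z)-boron enolate adds to the aldehyde through a Zimmerman–Traxler chair whose accessible face is fixed by the (S)-benzyl group of the auxiliary, which sets C-2 as S and C-3 as R, that is the threo (αR,βR) pattern of the future glycerol unit.

Step 7
Reactants: 11 syn-aldol imide
Product: 12 (1R,2R)-1-[4-(benzyloxy)-3-methoxyphenyl]-2-(2,6-dimethoxy-4-vinylphenoxy)propane-1,3-diol
Conditions: NaBH4, THF/H2O, 0 °C to rt
Reagents that add atoms: none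
Why: Chemoselective borohydride reduction of the activated imide carbonyl releases the primary alcohol and the recoverable auxiliary while the styrene and the stereocentres stay untouched.

Step 8
Reactants: 12 threo diol
Product: 13 primary TBS ether of 12
Conditions: TBSCl, imidazole, CH2Cl2, 0 °C
Reagents that add atoms: tert-butyldimethylsilyl chloride, CC(C)(C)[Si](C)(C)Cl
Why: Steric differentiation in silyl ether formation protects the primary hydroxyl and leaves the hindered secondary benzylic hydroxyl free for inversion.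

Step 9
Reactants: 13 threo benzylic alcohol
Product: 14 (1S,2R)-1-[4-(benzyloxy)-3-methoxyphenyl]-3-[(tert-butyldimethylsilyl)oxy]-2-(2,6-dimethoxy-4-vinylphenoxy)propyl benzoate
Conditions: PhCO2H, PPh3, DIAD, THF, 0 °C to rt
Reagents that add atoms: benzoic acid, OC(=O)c1ccccc1
Why: Mitsunobu reaction: SN2 attack of benzoate on the benzylic alkoxyphosphonium ion inverts C-α from R to S, which converts the threo aldol pattern into the erythro (αS,βR) unit G3 and at the same time masks the α-oxygen as an ester.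

Step 10
Reactants: 14 erythro styrene (protected S2–G3 unit); 5 allyl ether epoxide (3 equiv)
Product: 15 epoxy (E)-cinnamyl ether joining the S1 and S2–G3 parts
Conditions: second-generation Grubbs catalyst (5 mol%), CH2Cl2, 40 °C
Reagents that add atoms: none
Why: Olefin cross-metathesis of the terminal allyl ether (used in excess) with the electron-rich styrene releases ethylene and should give the (E)-cinnamyl ether; the alkene geometry is erased in the next step and no stereocentre is involved.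

Step 11
Reactants: 15 epoxy cinnamyl ether
Product: 18 (7R,8S,7′R,8′S)-furofuran with TIPS-protected ring S1 and protected unit G3 on ring S2, via benzylic organotitanium 16 (not isolated), via benzylic iodide 17 (not isolated)
Conditions: Cp2TiCl2 (2.5 equiv), Zn dust, THF, rt; 15 added slowly; then I2, 60 °C
Reagents that add atoms: none
Why: Cp2TiCl (trivalent titanium) opens the terminal epoxide of 15 by single-electron transfer to the secondary C-8 radical bearing a CH2O–Ti group, which adds to the cinnamyl double bond and leaves a benzylic C-7′ radical that a second Cp2TiCl traps as organotitanium 16; iodine turns 16 into benzylic iodide 17, whose C–I bond ionises with the help of the trialkoxyphenyl ring S2 so that the titanium-bound O-9 forms the C-7′–O bond. The closest known reaction type is the titanocene-mediated radical cyclisation of epoxy cinnamyl ethers with iodine-induced etherification that is established for furofuran lignans. Ring A closes by 5-exo-trig radical addition of C-8 to C-8′, ring B by 5-exo-tet displacement at C-7′ with SN1 character. Because the C-8 radical is planar the epoxide configuration is erased and C-7 alone controls the new stereocentres: in the chair-like Beckwith–Houk transition state the aryl group on C-7 sits pseudo-equatorial, which places the CH2O–Ti group on C-8 trans to it and the benzylic arm on C-8′ cis to that group. C-7′ is set in the etherification, where the cis-fused bicycle admits ring S2 only on the convex exo face, so both epimers of 17 converge on the (7′R) product. The step needs cyclisation to outrun reduction of the β-titanoxy radical to an alkene and must leave the benzoate, silyl and benzyl groups untouched; the fast styrene-type acceptor and the mild, neutral trivalent-titanium medium should secure both.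

Step 12
Reactants: 18 TIPS-protected furofuran
Product: 19 furofuran with free ring S1 phenol
Conditions: TBAF (1.1 equiv), AcOH (1.1 equiv), THF, 0 °C
Reagents that add atoms: none
Why: Fluoride-induced Si–O cleavage of the aryl silyl ether, which is much faster than that of the primary alkyl TBS ether because phenoxide is the better leaving group, frees the ring S1 phenol, while the acetic acid buffer protects the benzoate.

Step 13
Reactants: 19 furofuran phenol; 7 (S)-4-benzyl-3-(chloroacetyl)oxazolidin-2-one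
Product: 20 furofuran whose ring S1 oxygen carries the glycolyl (S)-oxazolidinone imide
Conditions: K2CO3, DMF, rt
Reagents that add atoms: none
Why: Williamson-type SN2 O-alkylation of the hindered phenoxide by the primary α-chloro imide installs the glycolate for unit G2; no new stereocentre.

Step 14
Reactants: 21 trans-isoeugenol; 22 (R)-4-benzyl-3-(chloroacetyl)oxazolidin-2-one
Product: 23 (R)-4-benzyl-3-[[2-methoxy-4-[(E)-prop-1-enyl]phenoxy]acetyl]oxazolidin-2-one
Conditions: K2CO3, DMF, rt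
Reagents that add atoms: none
Why: Williamson-type SN2 O-alkylation of the phenoxide by the α-chloro imide, with the propenyl group serving as a masked aldehyde for ring G2; no new stereocentre.

Step 15
Reactants: 23 aryloxyacetyl imide; 9 4-(benzyloxy)-3-methoxybenzaldehyde
Product: 25 (2R,3S) syn-aldol imide of the G2–G1 unit, via dibutylboron enolate 24 (not isolated)
Conditions: Bu2BOTf, i-Pr2NEt, CH2Cl2, −78 °C to 0 °C; then 9, −78 °C to 0 °C; pH 7 buffer, MeOH, H2O2
Reagents that add atoms: none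
Why: Evans syn-aldol reaction as in step 6 but with the enantiomeric auxiliary, whose (R)-benzyl group directs the Zimmerman–Traxler chair to the opposite enolate face and sets C-2 as R and C-3 as S, that is the threo (αS,βS) pattern.

Step 16
Reactants: 25 syn-aldol imide
Product: 26 (1S,2S)-1-[4-(benzyloxy)-3-methoxyphenyl]-2-[2-methoxy-4-[(E)-prop-1-enyl]phenoxy]propane-1,3-diol
Conditions: NaBH4, THF/H2O, 0 °C to rt
Reagents that add atoms: none
Why: Chemoselective borohydride reduction of the imide carbonyl gives the primary alcohol and the recoverable auxiliary without touching the propenyl group or the stereocentres.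

Step 17
Reactants: 26 threo diol
Product: 27 primary TBS ether of 26
Conditions: TBSCl, imidazole, CH2Cl2, 0 °C
Reagents that add atoms: tert-butyldimethylsilyl chloride, CC(C)(C)[Si](C)(C)Cl
Why: Selective silylation of the primary hydroxyl by steric differentiation leaves the benzylic hydroxyl free for inversion.

Step 18
Reactants: 27 threo benzylic alcohol
Product: 28 (1R,2S)-1-[4-(benzyloxy)-3-methoxyphenyl]-3-[(tert-butyldimethylsilyl)oxy]-2-[2-methoxy-4-[(E)-prop-1-enyl]phenoxy]propyl benzoate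
Conditions: PhCO2H, PPh3, DIAD, THF, 0 °C to rt
Reagents that add atoms: benzoic acid, OC(=O)c1ccccc1
Why: Mitsunobu reaction: SN2 inversion at C-α by benzoate turns the (αS,βS) pattern into the erythro (αR,βS) pattern of unit G1 and protects the α-oxygen.

Step 19
Reactants: 28 erythro propenylarene
Product: 30 (1R,2S)-1-[4-(benzyloxy)-3-methoxyphenyl]-3-[(tert-butyldimethylsilyl)oxy]-2-(4-formyl-2-methoxyphenoxy)propyl benzoate, via vicinal diol 29 (not isolated)
Conditions: OsO4 (2 mol%), NaIO4, 2,6-lutidine, dioxane/H2O, rt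
Reagents that add atoms: sodium periodate, [Na+].[O-]I(=O)(=O)=O (oxygen relayed by catalytic osmium tetroxide, O=[Os](=O)(=O)=O)
Why: Lemieux–Johnson oxidation: osmium-catalysed dihydroxylation of the propenyl group and periodate cleavage of the diol unmask the aldehyde of ring G2 under neutral conditions that leave the benzoate, the silyl ether and the stereocentres intact.

Step 20
Reactants: 20 furofuran glycolyl imide; 30 aldehyde carrying protected unit G1
Product: 32 (2S,3R) syn-aldol imide linking the core to the G2–G1 chain, via dibutylboron enolate 31 (not isolated)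
Conditions: Bu2BOTf, i-Pr2NEt, CH2Cl2, −78 °C to 0 °C; then 30, −78 °C to 0 °C; pH 7 buffer, MeOH, H2O2
Reagents that add atoms: none
Why: Evans syn-aldol reaction: the (Z)-boron enolate of the (S)-auxiliary glycolate adds to aldehyde 30 under reagent control through a Zimmerman–Traxler chair, which sets C-α (R) and C-β (R) of the threo unit G2 irrespective of the remote stereocentres.

Step 21
Reactants: 32 syn-aldol imide
Product: 33 target protected as two aryl benzyl ethers and two primary TBS ethers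
Conditions: LiBH4 (excess), THF/MeOH, 0 °C to rt
Reagents that add atoms: none
Why: Borohydride reduction of the imide to the primary alcohol together with reductive cleavage of both benzoate esters frees three hydroxyls in one operation, and because the phenols are still benzylated no quinone methide can form from the benzylic esters.

Step 22
Reactants: 33 bis-TBS bis-benzyl ether
Product: 34 target protected as two aryl benzyl ethers
Conditions: TBAF, THF, rt
Reagents that add atoms: none
Why: Fluoride-induced cleavage of the two primary TBS ethers; no stereocentre is affected.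

Step 23
Reactants: 34 bis-benzyl ether
Product: 35 CNP0316493.1
Conditions: H2 (1 atm), Pd/C (10%), EtOAc/EtOH, rt
Reagents that add atoms: none
Why: Catalytic hydrogenolysis of the two aryl benzyl ethers under mild conditions, which are cleaved much faster than the benzylic C–O bonds of the furofuran and of the secondary alcohols, should deliver the target.

Compound list

1 | syringaldehyde (4-hydroxy-3,5-dimethoxybenzaldehyde) | COc1cc(C=O)cc(OC)c1O | starting material
2 | 3,5-dimethoxy-4-(triisopropylsilyloxy)benzaldehyde | COc1cc(C=O)cc(OC)c1O[Si](C(C)C)(C(C)C)C(C)C | intermediate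
3 | racemic 1-[3,5-dimethoxy-4-(triisopropylsilyloxy)phenyl]prop-2-en-1-ol | C=CC(O)c1cc(OC)c(O[Si](C(C)C)(C(C)C)C(C)C)c(OC)c1 | intermediate
4 | (S)-[3,5-dimethoxy-4-(triisopropylsilyloxy)phenyl][(2R)-oxiran-2-yl]methanol (erythro epoxy alcohol) | COc1cc([C@H](O)[C@H]2CO2)cc(OC)c1O[Si](C(C)C)(C(C)C)C(C)C | intermediate
5 | (2R)-2-[(S)-(allyloxy)[3,5-dimethoxy-4-(triisopropylsilyloxy)phenyl]methyl]oxirane | COc1cc([C@H](OCC=C)[C@H]2CO2)cc(OC)c1O[Si](C(C)C)(C(C)C)C(C)C | intermediate
6 | canolol (2,6-dimethoxy-4-vinylphenol) | C=Cc1cc(OC)c(O)c(OC)c1 | starting material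
7 | (S)-4-benzyl-3-(chloroacetyl)oxazolidin-2-one | O=C(CCl)N1[C@@H](Cc2ccccc2)COC1=O | starting material
8 | (S)-4-benzyl-3-[(2,6-dimethoxy-4-vinylphenoxy)acetyl]oxazolidin-2-one | C=Cc1cc(OC)c(OCC(=O)N2[C@@H](Cc3ccccc3)COC2=O)c(OC)c1 | intermediate
9 | 4-(benzyloxy)-3-methoxybenzaldehyde (O-benzylvanillin) | COc1cc(C=O)ccc1OCc1ccccc1 | starting material
10 | dibutylboron (Z)-enolate of 8 (not isolated) | C=Cc1cc(OC)c(O/C=C(\OB(CCCC)CCCC)N2[C@@H](Cc3ccccc3)COC2=O)c(OC)c1 | intermediate
11 | (S)-4-benzyl-3-[(2S,3R)-3-[4-(benzyloxy)-3-methoxyphenyl]-2-(2,6-dimethoxy-4-vinylphenoxy)-3-hydroxypropanoyl]oxazolidin-2-one | C=Cc1cc(OC)c(O[C@H](C(=O)N2[C@@H](Cc3ccccc3)COC2=O)[C@H](O)c2ccc(OCc3ccccc3)c(OC)c2)c(OC)c1 | intermediate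
12 | (1R,2R)-1-[4-(benzyloxy)-3-methoxyphenyl]-2-(2,6-dimethoxy-4-vinylphenoxy)propane-1,3-diol (threo) | C=Cc1cc(OC)c(O[C@H](CO)[C@H](O)c2ccc(OCc3ccccc3)c(OC)c2)c(OC)c1 | intermediate
13 | (1R,2R)-1-[4-(benzyloxy)-3-methoxyphenyl]-3-[(tert-butyldimethylsilyl)oxy]-2-(2,6-dimethoxy-4-vinylphenoxy)propan-1-ol | C=Cc1cc(OC)c(O[C@H](CO[Si](C)(C)C(C)(C)C)[C@H](O)c2ccc(OCc3ccccc3)c(OC)c2)c(OC)c1 | intermediate
14 | (1S,2R)-1-[4-(benzyloxy)-3-methoxyphenyl]-3-[(tert-butyldimethylsilyl)oxy]-2-(2,6-dimethoxy-4-vinylphenoxy)propyl benzoate (erythro) | C=Cc1cc(OC)c(O[C@H](CO[Si](C)(C)C(C)(C)C)[C@@H](OC(=O)c2ccccc2)c2ccc(OCc3ccccc3)c(OC)c2)c(OC)c1 | intermediate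
15 | (1S,2R)-1-[4-(benzyloxy)-3-methoxyphenyl]-3-[(tert-butyldimethylsilyl)oxy]-2-[4-[(E)-3-[(S)-[3,5-dimethoxy-4-(triisopropylsilyloxy)phenyl][(2R)-oxiran-2-yl]methoxy]prop-1-en-1-yl]-2,6-dimethoxyphenoxy]propyl benzoate | COc1cc([C@H](OC/C=C/c2cc(OC)c(O[C@H](CO[Si](C)(C)C(C)(C)C)[C@@H](OC(=O)c3ccccc3)c3ccc(OCc4ccccc4)c(OC)c3)c(OC)c2)[C@H]2CO2)cc(OC)c1O[Si](C(C)C)(C(C)C)C(C)C | intermediate
16 | ring A tetrahydrofuran from 15 with Cp2TiCl bound to C-7′ and to O-9 (tetravalent titanium; C-7′ epimers; cyclopentadienyl rings drawn σ-bonded; not isolated) | COc1cc([C@@H]2OC[C@@H](C([Ti](Cl)(C3C=CC=C3)C3C=CC=C3)c3cc(OC)c(O[C@H](CO[Si](C)(C)C(C)(C)C)[C@@H](OC(=O)c4ccccc4)c4ccc(OCc5ccccc5)c(OC)c4)c(OC)c3)[C@H]2CO[Ti](Cl)(C2C=CC=C2)C2C=CC=C2)cc(OC)c1O[Si](C(C)C)(C(C)C)C(C)C | intermediate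
17 | C-7′ iodide of 16 with O-9 still titanium-bound (C-7′ epimers; not isolated) | COc1cc([C@@H]2OC[C@@H](C(I)c3cc(OC)c(O[C@H](CO[Si](C)(C)C(C)(C)C)[C@@H](OC(=O)c4ccccc4)c4ccc(OCc5ccccc5)c(OC)c4)c(OC)c3)[C@H]2CO[Ti](Cl)(C2C=CC=C2)C2C=CC=C2)cc(OC)c1O[Si](C(C)C)(C(C)C)C(C)C | intermediate
18 | (1S,2R)-1-[4-(benzyloxy)-3-methoxyphenyl]-3-[(tert-butyldimethylsilyl)oxy]-2-[4-[(1R,3aS,4R,6aS)-4-[3,5-dimethoxy-4-(triisopropylsilyloxy)phenyl]tetrahydro-1H,3H-furo[3,4-c]furan-1-yl]-2,6-dimethoxyphenoxy]propyl benzoate | COc1cc([C@@H]2OC[C@@H]3[C@H]2CO[C@H]3c2cc(OC)c(O[C@H](CO[Si](C)(C)C(C)(C)C)[C@@H](OC(=O)c3ccccc3)c3ccc(OCc4ccccc4)c(OC)c3)c(OC)c2)cc(OC)c1O[Si](C(C)C)(C(C)C)C(C)C | intermediate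
19 | (1S,2R)-1-[4-(benzyloxy)-3-methoxyphenyl]-3-[(tert-butyldimethylsilyl)oxy]-2-[4-[(1R,3aS,4R,6aS)-4-(4-hydroxy-3,5-dimethoxyphenyl)tetrahydro-1H,3H-furo[3,4-c]furan-1-yl]-2,6-dimethoxyphenoxy]propyl benzoate | COc1cc([C@@H]2OC[C@@H]3[C@H]2CO[C@H]3c2cc(OC)c(O[C@H](CO[Si](C)(C)C(C)(C)C)[C@@H](OC(=O)c3ccccc3)c3ccc(OCc4ccccc4)c(OC)c3)c(OC)c2)cc(OC)c1O | intermediate
20 | 19 alkylated on the ring S1 phenol oxygen with the CH2C(=O)–[(S)-4-benzyl-2-oxooxazolidin-3-yl] group | COc1cc([C@@H]2OC[C@@H]3[C@H]2CO[C@H]3c2cc(OC)c(O[C@H](CO[Si](C)(C)C(C)(C)C)[C@@H](OC(=O)c3ccccc3)c3ccc(OCc4ccccc4)c(OC)c3)c(OC)c2)cc(OC)c1OCC(=O)N1[C@@H](Cc2ccccc2)COC1=O | intermediate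
21 | trans-isoeugenol (2-methoxy-4-[(E)-prop-1-enyl]phenol) | C/C=C/c1ccc(O)c(OC)c1 | starting material
22 | (R)-4-benzyl-3-(chloroacetyl)oxazolidin-2-one | O=C(CCl)N1[C@H](Cc2ccccc2)COC1=O | starting material
23 | (R)-4-benzyl-3-[[2-methoxy-4-[(E)-prop-1-enyl]phenoxy]acetyl]oxazolidin-2-one | C/C=C/c1ccc(OCC(=O)N2[C@H](Cc3ccccc3)COC2=O)c(OC)c1 | intermediate
24 | dibutylboron (Z)-enolate of 23 (not isolated) | C/C=C/c1ccc(O/C=C(\OB(CCCC)CCCC)N2[C@H](Cc3ccccc3)COC2=O)c(OC)c1 | intermediate
25 | (R)-4-benzyl-3-[(2R,3S)-3-[4-(benzyloxy)-3-methoxyphenyl]-3-hydroxy-2-[2-methoxy-4-[(E)-prop-1-enyl]phenoxy]propanoyl]oxazolidin-2-one | C/C=C/c1ccc(O[C@@H](C(=O)N2[C@H](Cc3ccccc3)COC2=O)[C@@H](O)c2ccc(OCc3ccccc3)c(OC)c2)c(OC)c1 | intermediate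
26 | (1S,2S)-1-[4-(benzyloxy)-3-methoxyphenyl]-2-[2-methoxy-4-[(E)-prop-1-enyl]phenoxy]propane-1,3-diol (threo) | C/C=C/c1ccc(O[C@@H](CO)[C@@H](O)c2ccc(OCc3ccccc3)c(OC)c2)c(OC)c1 | intermediate
27 | (1S,2S)-1-[4-(benzyloxy)-3-methoxyphenyl]-3-[(tert-butyldimethylsilyl)oxy]-2-[2-methoxy-4-[(E)-prop-1-enyl]phenoxy]propan-1-ol | C/C=C/c1ccc(O[C@@H](CO[Si](C)(C)C(C)(C)C)[C@@H](O)c2ccc(OCc3ccccc3)c(OC)c2)c(OC)c1 | intermediate
28 | (1R,2S)-1-[4-(benzyloxy)-3-methoxyphenyl]-3-[(tert-butyldimethylsilyl)oxy]-2-[2-methoxy-4-[(E)-prop-1-enyl]phenoxy]propyl benzoate (erythro) | C/C=C/c1ccc(O[C@@H](CO[Si](C)(C)C(C)(C)C)[C@H](OC(=O)c2ccccc2)c2ccc(OCc3ccccc3)c(OC)c2)c(OC)c1 | intermediate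
29 | vicinal diol from dihydroxylation of the propenyl group of 28 (diastereomer mixture; not isolated) | CC(O)C(O)c1ccc(O[C@@H](CO[Si](C)(C)C(C)(C)C)[C@H](OC(=O)c2ccccc2)c2ccc(OCc3ccccc3)c(OC)c2)c(OC)c1 | intermediate
30 | (1R,2S)-1-[4-(benzyloxy)-3-methoxyphenyl]-3-[(tert-butyldimethylsilyl)oxy]-2-(4-formyl-2-methoxyphenoxy)propyl benzoate | O=Cc1ccc(O[C@@H](CO[Si](C)(C)C(C)(C)C)[C@H](OC(=O)c2ccccc2)c2ccc(OCc3ccccc3)c(OC)c2)c(OC)c1 | intermediate
31 | dibutylboron (Z)-enolate of 20 (not isolated) | COc1cc([C@@H]2OC[C@@H]3[C@H]2CO[C@H]3c2cc(OC)c(O[C@H](CO[Si](C)(C)C(C)(C)C)[C@@H](OC(=O)c3ccccc3)c3ccc(OCc4ccccc4)c(OC)c3)c(OC)c2)cc(OC)c1O/C=C(\OB(CCCC)CCCC)N1[C@@H](Cc2ccccc2)COC1=O | intermediate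
32 | syn-aldol adduct of 20 and 30: (S)-oxazolidinone imide of the (2S,3R)-3-hydroxypropanoic acid that carries the ring S1 oxygen on C-2 and ring G2 (with protected unit G1) on C-3 | COc1cc([C@@H](OC(=O)c2ccccc2)[C@H](CO[Si](C)(C)C(C)(C)C)Oc2ccc([C@@H](O)[C@@H](C(=O)N3[C@@H](Cc4ccccc4)COC3=O)Oc3c(OC)cc([C@@H]4OC[C@@H]5[C@H]4CO[C@H]5c4cc(OC)c(O[C@H](CO[Si](C)(C)C(C)(C)C)[C@@H](OC(=O)c5ccccc5)c5ccc(OCc6ccccc6)c(OC)c5)c(OC)c4)cc3OC)cc2OC)ccc1OCc1ccccc1 | intermediate
33 | target with both phenols as benzyl ethers and the primary hydroxyls of G1 and G3 as TBS ethers | COc1cc([C@@H](O)[C@H](CO[Si](C)(C)C(C)(C)C)Oc2ccc([C@@H](O)[C@@H](CO)Oc3c(OC)cc([C@@H]4OC[C@@H]5[C@H]4CO[C@H]5c4cc(OC)c(O[C@H](CO[Si](C)(C)C(C)(C)C)[C@@H](O)c5ccc(OCc6ccccc6)c(OC)c5)c(OC)c4)cc3OC)cc2OC)ccc1OCc1ccccc1 | intermediate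
34 | target with both phenols as benzyl ethers | COc1cc([C@@H](O)[C@H](CO)Oc2ccc([C@@H](O)[C@@H](CO)Oc3c(OC)cc([C@@H]4OC[C@@H]5[C@H]4CO[C@H]5c4cc(OC)c(O[C@H](CO)[C@@H](O)c5ccc(OCc6ccccc6)c(OC)c5)c(OC)c4)cc3OC)cc2OC)ccc1OCc1ccccc1 | intermediate
35 | CNP0316493.1 | COc1cc([C@@H](O)[C@H](CO)Oc2ccc([C@@H](O)[C@@H](CO)Oc3c(OC)cc([C@@H]4OC[C@@H]5[C@H]4CO[C@H]5c4cc(OC)c(O[C@H](CO)[C@@H](O)c5ccc(O)c(OC)c5)c(OC)c4)cc3OC)cc2OC)ccc1O | target

Total step count: 23. Longest linear sequence: 13 steps (steps 5 to 13 and 20 to 23, from canolol 6).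

Steps most likely to fail

Step 11 (key step). The β-titanoxy radical may be reduced and eliminated to an alkene before it cyclises, or the benzylic titanium species may be protonated instead of iodinated, so that ring B does not close. Fallback: setting out from 15, the same Cp2TiCl cyclisation is run without iodine and quenched with aqueous acid, which should give the ring A alcohol (2R,3S,4S)-2-aryl-4-benzyl-3-(hydroxymethyl)tetrahydrofuran F1. Benzylic dehydrogenation of F1 with DDQ in CH2Cl2 (oxidative C–H etherification through the quinoid cation at C-7′, captured by the C-9 hydroxyl) then comes back to the route at 18.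

Step 10. Homodimerisation of the styrene to a stilbene and of the allyl ether may outpace the cross reaction, or the electron-rich styrene may give a sluggish ruthenium benzylidene. Fallback without metathesis: setting out from 14, OsO4/NaIO4 cleavage of the vinyl group gives benzaldehyde F2. Wittig reaction with (triphenylphosphoranylidene)acetaldehyde gives (E)-cinnamaldehyde F3, and Luche reduction (NaBH4, CeCl3·7H2O) gives cinnamyl alcohol F4. Appel bromination (CBr4, PPh3) gives cinnamyl bromide F5, and Williamson alkylation of epoxy alcohol 4 with F5 (NaH, THF, 0 °C) comes back to the route at 15.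

Step 9 (the same concern applies to step 18). Partial ionisation of the electron-rich benzylic alkoxyphosphonium ion may lead to incomplete inversion or to elimination. Fallback: setting out from 13, Dess–Martin oxidation gives aryl ketone F6. Chelation-controlled reduction with Zn(BH4)2 (zinc bridged between the carbonyl and the α-aryloxy oxygen, hydride delivered from the face of the small substituent) should give erythro alcohol F7. Benzoylation (BzCl, pyridine, DMAP) comes back to the route at 14.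

Further compounds

F1 | step 11 | (1S,2R)-1-[4-(benzyloxy)-3-methoxyphenyl]-3-[(tert-butyldimethylsilyl)oxy]-2-[4-[[(3S,4S,5R)-5-[3,5-dimethoxy-4-(triisopropylsilyloxy)phenyl]-4-(hydroxymethyl)tetrahydrofuran-3-yl]methyl]-2,6-dimethoxyphenoxy]propyl benzoate | COc1cc([C@@H]2OC[C@@H](Cc3cc(OC)c(O[C@H](CO[Si](C)(C)C(C)(C)C)[C@@H](OC(=O)c4ccccc4)c4ccc(OCc5ccccc5)c(OC)c4)c(OC)c3)[C@H]2CO)cc(OC)c1O[Si](C(C)C)(C(C)C)C(C)C
F2 | step 10 | (1S,2R)-1-[4-(benzyloxy)-3-methoxyphenyl]-3-[(tert-butyldimethylsilyl)oxy]-2-(4-formyl-2,6-dimethoxyphenoxy)propyl benzoate | O=Cc1cc(OC)c(O[C@H](CO[Si](C)(C)C(C)(C)C)[C@@H](OC(=O)c2ccccc2)c2ccc(OCc3ccccc3)c(OC)c2)c(OC)c1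
F3 | step 10 | (1S,2R)-1-[4-(benzyloxy)-3-methoxyphenyl]-3-[(tert-butyldimethylsilyl)oxy]-2-[2,6-dimethoxy-4-[(E)-3-oxoprop-1-enyl]phenoxy]propyl benzoate | O=C/C=C/c1cc(OC)c(O[C@H](CO[Si](C)(C)C(C)(C)C)[C@@H](OC(=O)c2ccccc2)c2ccc(OCc3ccccc3)c(OC)c2)c(OC)c1
F4 | step 10 | (1S,2R)-1-[4-(benzyloxy)-3-methoxyphenyl]-3-[(tert-butyldimethylsilyl)oxy]-2-[4-[(E)-3-hydroxyprop-1-enyl]-2,6-dimethoxyphenoxy]propyl benzoate | OC/C=C/c1cc(OC)c(O[C@H](CO[Si](C)(C)C(C)(C)C)[C@@H](OC(=O)c2ccccc2)c2ccc(OCc3ccccc3)c(OC)c2)c(OC)c1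
F5 | step 10 | (1S,2R)-1-[4-(benzyloxy)-3-methoxyphenyl]-2-[4-[(E)-3-bromoprop-1-enyl]-2,6-dimethoxyphenoxy]-3-[(tert-butyldimethylsilyl)oxy]propyl benzoate | BrC/C=C/c1cc(OC)c(O[C@H](CO[Si](C)(C)C(C)(C)C)[C@@H](OC(=O)c2ccccc2)c2ccc(OCc3ccccc3)c(OC)c2)c(OC)c1
F6 | step 9 | (2R)-1-[4-(benzyloxy)-3-methoxyphenyl]-3-[(tert-butyldimethylsilyl)oxy]-2-(2,6-dimethoxy-4-vinylphenoxy)propan-1-one | C=Cc1cc(OC)c(O[C@H](CO[Si](C)(C)C(C)(C)C)C(=O)c2ccc(OCc3ccccc3)c(OC)c2)c(OC)c1
F7 | step 9 | (1S,2R)-1-[4-(benzyloxy)-3-methoxyphenyl]-3-[(tert-butyldimethylsilyl)oxy]-2-(2,6-dimethoxy-4-vinylphenoxy)propan-1-ol (erythro) | C=Cc1cc(OC)c(O[C@H](CO[Si](C)(C)C(C)(C)C)[C@@H](O)c2ccc(OCc3ccccc3)c(OC)c2)c(OC)c1
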